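Thursday's flask holds a small charge, 0.0260 M of starting material with 0.0400 M of partner, so by the overall equation starting material is the limiting reagent. I wanted its target at 9.7 h.

| flask | starting material | partner | time |
|---|---|---|---|
| Tuesday's | 0.0800 M | 0.0800 M |  |
| Sunday's | 0.0480 M | 0.0480 M |  |
| Saturday's | 0.120 M | 0.0800 M |  |
| Thursday's | 0.0260 M | 0.0400 M | 9.7 h |

| run | time / h | [target] / M |
|---|---|---|
| Tuesday's run | 1.6 | 0.0086 |
| Tuesday's run | 3.2 | 0.0196 |
| Tuesday's run | 4.8 | 0.0246 |
| Tuesday's run | 6.5 | 0.0281 |
| Tuesday's run | 8.1 | 0.0285 |
| Tuesday's run | 9.7 | 0.0295 |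
| Sunday's run | 1.6 | 0.0030 |
| Sunday's run | 3.2 | 0.0065 |
| Sunday's run | 4.8 | 0.0106 |
| Sunday's run | 6.5 | 0.0132 |
| Sunday's run | 8.1 | 0.0141 |
| Sunday's run | 9.7 | 0.0147 |
| Saturday's run | 1.6 | 0.0147 |
| Saturday's run | 3.2 | 0.0317 |
| Saturday's run | 4.8 | 0.0383 |
| Saturday's run | 6.5 | 0.0409 |
| Saturday's run | 8.1 | 0.0428 |
| Saturday's run | 9.7 | 0.0441 |

(standard deviation of a reading: 4 × 10⁻⁴ M)

1. the power of [starting material] that the first rate follows, about the charge of the Tuesday's run; measure it at two percent of starting material made into target (one fixed amount of target, the same in the runs compared)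
2. the power of [partner] that the first rate follows, about the charge of the Tuesday's run; measure it at two percent of starting material made into target
3. target in the Thursday's run at 9.7 h, as a share of the starting material charged

- Overall: starting material + partner -> target.
- Constant volume, constant temperature.
- "The second partner" is partner.
- An order is taken over about fifteen percent of the charge, up and down.

1. Let S and R be the charges of starting material and partner, and P the target made. I divided the two falling concentrations out of the readings. The clock J, the second-order integral, is the sum of dP/((S−P)(R−P)) from the start to a reading. It equals ln[R(S−P)/(S(R−P))]/(S−R), or one over S−P less one over S where S equals R. Flasks whose rate follows the product of the two concentrations, times a factor of time they share, reach one J at one time.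

2. At 9.7 h, J reads 7.30 M⁻¹ in Tuesday's run and 8.58 M⁻¹ in Saturday's. The clock at 9.7 h in Sunday's run reads 9.20 M⁻¹.

3. The scatter of a reading puts about 0.361 M⁻¹ on Sunday's clock, and Sunday's stands 1.89 M⁻¹ above Tuesday's. So the three runs do not share one J.

4. Sunday's run has the lowest charge and the highest clock. Its partner charge is also the nearest to Thursday's, so I carried Sunday's clock over.

5. Turned round, J gives (S−P)/(R−P) = (S/R)exp(J(S−R)), which is 0.571 for Thursday. That puts my estimate of the target at 28.2% of the starting material charged. The weak link is that Thursday's charge lies below every run.

The forecast, on its own reading of the same clock (“For Thursday I expect about 9”), gave 28%. For the orders it gave 1.3 in starting material and 0.9 in partner, with “Saturday against Tuesday gives a starting-material order near 1.3”.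

The flask gave 30.1% for Thursday, with orders 0.76 in starting material and 0.70 in partner.

    starting material ⇌ intermediate + by-product (0.6084 h⁻¹, 0.8676 M⁻¹ h⁻¹)
    intermediate + partner → target (1.998 M⁻¹ h⁻¹)
    starting material + partner + target → 2 target (209.5 M⁻² h⁻¹)
    target + partner → side product (2.174 M⁻¹ h⁻¹)

Where the same amount of target stood, Saturday's run went 1.4 times as fast as Tuesday's, while their first readings stand in the ratio 1.71. Thursday's share, put on the clock, reads 10.0 M⁻¹, which is 0.800 M⁻¹ further on than Sunday's 9.20 M⁻¹.

The numbers in the tables are simulated for substances that don't exist; scatter was added.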